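**Plan**

- Ring A (C1′ cinnamoyl, C2′ OH, C3′ carrying C5 of the heptane chain, C4′ OH, C5′ H, C6′ OMe) is an acylphloroglucinol monomethyl ether, i.e. a folded 3,5,7-tricarbonyl chain with C6′ as a methyl enol ether. The C3 hydroxyl is 1,5-related to C2′, so the ester end of that chain can be the δ-lactone O–C3–C4–C5–C3′–C2′.
- Cuts: the three aryl MOM ethers; C1′–C2′ (Claisen closure of ring A that opens the lactone) to β-keto lactone 20; C4′–C5′ (acyl imidazolide of acid 12 plus γ-dienolate of methoxy dienone 17); C3′–CO2H; C5–C6 (alkenyl boronate 3 onto dihydropyranone 9); the lactone C=C (metathesis) and C3–C4 (allylation of aldehyde 6).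
- Forward: the δ-lactone ring is built first and carries C3. The styryl arm (C6, C7, ring C) is added at C5, C3′ is carboxylated, the C4′–C5′–C6′(OMe)=C1′–CO–CH=CH–ring B chain is joined, and ring A is closed last with release of the C3 hydroxyl.
- Stereochemistry: C3 (S) from a Keck asymmetric allylation; C5 (R) from substrate-controlled 1,4-addition anti to the C3 side chain on the lactone (4,6-trans). Ring A formation makes no stereocentre. The E alkenes come from boron–Wittig olefination and aldol dehydration.

Key step: step 13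

Remark: C1–C7 number the heptane chain (C1 at ring D, C7 at ring C) and C1′–C6′ ring A; Ar = 4-(methoxymethoxy)phenyl in the longer names; 4-methoxypent-3-en-2-one is used as its commercial E isomer.

Step 1
Reactants: 1 4-hydroxybenzaldehyde
Product: 2 4-(methoxymethoxy)benzaldehyde
Conditions: MOMCl, iPr2NEt, CH2Cl2, 0 → 23 °C
Reagents that add atoms: chloromethyl methyl ether, COCCl
Why: Williamson-type O-alkylation of the phenol gives an acetal ether that is inert to the bases and organometallic reagents used later and is removed by mild acid at the end.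

Step 2
Reactants: 2 4-(methoxymethoxy)benzaldehyde
Product: 3 2-{(E)-2-[4-(methoxymethoxy)phenyl]ethenyl}-4,4,5,5-tetramethyl-1,3,2-dioxaborolane
Conditions: CH2(Bpin)2, LiTMP, THF, 0 °C; then 2, −78 → 23 °C
Reagents that add atoms: bis(4,4,5,5-tetramethyl-1,3,2-dioxaborolan-2-yl)methane, CC1(C)OB(CB2OC(C)(C)C(C)(C)O2)OC1(C)C
Why: Boron–Wittig olefination, in which the lithiated geminal bis(boronate) adds to the aldehyde and syn elimination of the B–O unit should give the E alkenyl boronate that later supplies C6, C7 and ring C.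

Step 3
Reactants: 4 methyl 3-(4-hydroxyphenyl)propanoate
Product: 5 methyl 3-[4-(methoxymethoxy)phenyl]propanoate
Conditions: MOMCl, iPr2NEt, CH2Cl2, 0 → 23 °C
Reagents that add atoms: chloromethyl methyl ether, COCCl
Why: Williamson-type O-alkylation of the phenol, as in step 1, protects ring D.

Step 4
Reactants: 5 methyl 3-[4-(methoxymethoxy)phenyl]propanoate
Product: 6 3-[4-(methoxymethoxy)phenyl]propanal
Conditions: DIBAL-H (1.1 equiv), CH2Cl2, −78 °C; MeOH, then aq. Rochelle salt
Reagents that add atoms: none
Why: Partial reduction of the methyl ester with DIBAL-H at low temperature stops at the aluminium hemiacetal, which gives the aldehyde on hydrolysis.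

Step 5
Reactants: 6 3-[4-(methoxymethoxy)phenyl]propanal
Product: 7 (3S)-1-[4-(methoxymethoxy)phenyl]hex-5-en-3-ol
Conditions: (R)-BINOL (20 mol%), Ti(OiPr)4 (10 mol%), 4 Å MS, CH2Cl2; allylSnBu3, −20 °C; aq. KF work-up
Reagents that add atoms: allyltributylstannane, C=CC[Sn](CCCC)(CCCC)CCCC
Why: Keck asymmetric allylation, in which the titanium–(R)-BINOL Lewis acid should direct the allyl group to the Re face of the aldehyde and so set C3 as S.

Step 6
Reactants: 7 (3S)-1-[4-(methoxymethoxy)phenyl]hex-5-en-3-ol
Product: 8 (3S)-1-[4-(methoxymethoxy)phenyl]hex-5-en-3-yl prop-2-enoate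
Conditions: acryloyl chloride, Et3N, DMAP (cat.), CH2Cl2, 0 °C
Reagents that add atoms: acryloyl chloride, C=CC(=O)Cl
Why: DMAP-catalysed O-acylation of the secondary alcohol installs the two carbons that become C3′ and C2′ of ring A.

Step 7
Reactants: 8 (3S)-1-[4-(methoxymethoxy)phenyl]hex-5-en-3-yl prop-2-enoate
Product: 9 (6S)-6-{2-[4-(methoxymethoxy)phenyl]ethyl}-5,6-dihydro-2H-pyran-2-one
Conditions: second-generation Grubbs catalyst RuCl2(=CHPh)(PCy3)(H2IMes) (3 mol%), CH2Cl2 (0.005 M), 40 °C
Reagents that add atoms: none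
Why: Ring-closing metathesis of the acrylate with the terminal alkene closes the six-membered unsaturated lactone with loss of ethene, as is routine for homoallylic acrylates.

Step 8
Reactants: 9 (6S)-6-{2-[4-(methoxymethoxy)phenyl]ethyl}-5,6-dihydro-2H-pyran-2-one; 3 E alkenyl boronate
Product: 10 (4S,6S)-4-[(E)-2-Ar-ethenyl]-6-(2-Ar-ethyl)oxan-2-one (4,6-trans)
Conditions: 3 (1.8 equiv), [Rh(cod)Cl]2 (2.5 mol%), KOH (0.3 equiv), 1,4-dioxane/H2O (10:1), 35 °C; work-up at pH 4
Reagents that add atoms: none
Why: Hayashi–Miyaura 1,4-addition, in which the alkenylrhodium species should add to the enoate face anti to the C6 side chain of the half-chair lactone, so that the new stereocentre C5 arises 4,6-trans, the relationship that corresponds to 3S,5R in the target.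

Step 9
Reactants: 10 trans lactone
Product: 12 (4R,6S)-4-[(E)-2-Ar-ethenyl]-6-(2-Ar-ethyl)-2-oxooxane-3-carboxylic acid as C3 epimers, via lithium enolate 11 (not isolated)
Conditions: LDA (1.1 equiv), THF, −78 °C; cannulated into CO2-saturated THF, −78 → −20 °C; aq. NaHSO4, 0 °C
Reagents that add atoms: carbon dioxide, O=C=O
Why: Carboxylation of the lactone lithium enolate gives the malonic half-acid, and the new centre C3′ may be a mixture of epimers because this carbon becomes aromatic later.

Step 10
Reactants: 13 (3E)-4-methoxypent-3-en-2-one; 2 4-(methoxymethoxy)benzaldehyde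
Product: 15 (4E)-1-hydroxy-5-methoxy-1-[4-(methoxymethoxy)phenyl]hex-4-en-3-one (racemic), via lithium enolate 14 (not isolated)
Conditions: LDA, THF, −78 °C; then 2, −78 °C; aq. NH4Cl
Reagents that add atoms: none
Why: Directed aldol addition, in which LDA removes the kinetically favoured α′ proton (acetyl methyl) of the vinylogous ester and leaves the γ-methyl group untouched; the racemic carbinol is erased in step 11.

Step 11
Reactants: 15 aldol adduct
Product: 17 (1E,4E)-5-methoxy-1-[4-(methoxymethoxy)phenyl]hexa-1,4-dien-3-one, via mesylate 16 (not isolated)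
Conditions: MsCl, Et3N (3 equiv), CH2Cl2, 0 → 23 °C
Reagents that add atoms: none
Why: Mesylation of the benzylic alcohol followed by E1cB elimination with triethylamine completes the aldol condensation and should give the conjugated E enone.

Step 12
Reactants: 12 lactone acid; 17 methoxy dienone
Product: 20 (4R,6S)-3-{(3E,6E)-3-methoxy-7-[4-(methoxymethoxy)phenyl]-5-oxohepta-3,6-dienoyl}-4-[(E)-2-Ar-ethenyl]-6-(2-Ar-ethyl)oxan-2-one as C3 epimers and enol tautomers, via acyl imidazolide 18 (not isolated), via lithium dienolate 19 (not isolated)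
Conditions: 12, CDI (1.05 equiv), THF, 0 → 23 °C; separately 17 (3.5 equiv), LiHMDS (3.4 equiv), THF, −78 °C; imidazolide solution added at −78 °C, then −40 °C; AcOH quench
Reagents that add atoms: none
Why: Crossed Claisen condensation, in which the lithium γ-dienolate of the β-methoxy dienone (which, like the dienolates of 3-methoxycrotonates, 4-methoxy-6-methylpyranones and dioxinones, reacts at its terminal carbon) is C-acylated by the acyl imidazole, while the excess dienolate takes up the acidic N–H and C–H protons.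

Step 13
Reactants: 20 β-keto lactone
Product: 21 (E)-1-{2,4-dihydroxy-6-methoxy-3-[(1E,3R,5S)-5-hydroxy-1,7-bis(Ar)hept-1-en-3-yl]phenyl}-3-[4-(methoxymethoxy)phenyl]prop-2-en-1-one
Conditions: DBU (2.5 equiv), MeCN, 23 → 50 °C; cold aq. citric acid
Reagents that add atoms: none
Why: DBU gives the monoanion of 20, which equilibrates by proton transfer between the C3′ enolate and the C5′/C1′ dienolate; in the dienolate the lactone carbonyl C2′ is not enolised and is attacked by C1′, the tetrahedral intermediate expels the C3 alkoxide (the lactone opens) and enolisation of the cyclohexadienone aromatises ring A. The closest known reaction type is the Claisen (Dieckmann-type) cyclisation of 3,5,7-tricarbonyl esters and of their methyl enol ethers to acylphloroglucinols. Ring A is the only ring closed, by 6-exo-trig C-acylation; no stereocentre is formed, and C3 and C5 carry no proton acidic enough for an amidine. The step needs C-acylation at C1′ to win over aldol, Michael and oxa-Michael closures: the C6′ enol ether removes the aldol mode that could aromatise, the aldol of C3′ onto the cinnamoyl ketone cannot dehydrate and reverts, the dienolate oxygens reach C2′ only through eight-membered rings, and the aromatic phenoxide is the only irreversible sink. A stoichiometric amidine instead of excess strong base keeps the substrate from resting as an unreactive dianion, and the δ-lactone is a better acyl donor than an open-chain ester.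

Step 14
Reactants: 21 tris(MOM) ether of calyxin A
Product: 22 calyxin A
Conditions: aq. HCl (2 M)/MeOH/THF (1:6:2), 23 → 35 °C
Reagents that add atoms: none
Why: Acid-catalysed acetal exchange with methanol removes the three aryl MOM ethers under conditions chosen to be mild enough for the chalcone, the 4-hydroxystyrene and the allylic–benzylic C5 centre.

**Compound list**

1 | 4-hydroxybenzaldehyde | O=Cc1ccc(O)cc1 | starting material
2 | 4-(methoxymethoxy)benzaldehyde | COCOc1ccc(C=O)cc1 | intermediate
3 | 2-{(E)-2-[4-(methoxymethoxy)phenyl]ethenyl}-4,4,5,5-tetramethyl-1,3,2-dioxaborolane | COCOc1ccc(/C=C/B2OC(C)(C)C(C)(C)O2)cc1 | intermediate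
4 | methyl 3-(4-hydroxyphenyl)propanoate | COC(=O)CCc1ccc(O)cc1 | starting material
5 | methyl 3-[4-(methoxymethoxy)phenyl]propanoate | COCOc1ccc(CCC(=O)OC)cc1 | intermediate
6 | 3-[4-(methoxymethoxy)phenyl]propanal | COCOc1ccc(CCC=O)cc1 | intermediate
7 | (3S)-1-[4-(methoxymethoxy)phenyl]hex-5-en-3-ol | C=CC[C@@H](O)CCc1ccc(OCOC)cc1 | intermediate
8 | (3S)-1-[4-(methoxymethoxy)phenyl]hex-5-en-3-yl prop-2-enoate | C=CC[C@@H](OC(=O)C=C)CCc1ccc(OCOC)cc1 | intermediate
9 | (6S)-6-{2-[4-(methoxymethoxy)phenyl]ethyl}-5,6-dihydro-2H-pyran-2-one | O=C1C=CC[C@H](CCc2ccc(OCOC)cc2)O1 | intermediate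
10 | (4S,6S)-4-{(E)-2-[4-(methoxymethoxy)phenyl]ethenyl}-6-{2-[4-(methoxymethoxy)phenyl]ethyl}oxan-2-one (4,6-trans) | O=C1C[C@@H](/C=C/c2ccc(OCOC)cc2)C[C@H](CCc2ccc(OCOC)cc2)O1 | intermediate
11 | lithium enolate of lactone 10 (O-lithio ketene acetal, formed in the flask) | [Li]OC1=C[C@@H](/C=C/c2ccc(OCOC)cc2)C[C@H](CCc2ccc(OCOC)cc2)O1 | intermediate
12 | (4R,6S)-4-{(E)-2-[4-(methoxymethoxy)phenyl]ethenyl}-6-{2-[4-(methoxymethoxy)phenyl]ethyl}-2-oxooxane-3-carboxylic acid (C3 epimers) | OC(=O)C1C(=O)O[C@@H](CCc2ccc(OCOC)cc2)C[C@@H]1/C=C/c1ccc(OCOC)cc1 | intermediate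
13 | (3E)-4-methoxypent-3-en-2-one | CO/C(C)=C/C(C)=O | starting material
14 | lithium (3E)-4-methoxypenta-1,3-dien-2-olate (kinetic enolate of 13, formed in the flask) | C=C(O[Li])/C=C(\C)OC | intermediate
15 | (4E)-1-hydroxy-5-methoxy-1-[4-(methoxymethoxy)phenyl]hex-4-en-3-one (racemic) | CO/C(C)=C/C(=O)CC(O)c1ccc(OCOC)cc1 | intermediate
16 | (4E)-5-methoxy-1-[4-(methoxymethoxy)phenyl]-3-oxohex-4-en-1-yl methanesulfonate (formed in the flask) | CO/C(C)=C/C(=O)CC(OS(C)(=O)=O)c1ccc(OCOC)cc1 | intermediate
17 | (1E,4E)-5-methoxy-1-[4-(methoxymethoxy)phenyl]hexa-1,4-dien-3-one | CO/C(C)=C/C(=O)/C=C/c1ccc(OCOC)cc1 | intermediate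
18 | (4R,6S)-3-(1H-imidazole-1-carbonyl)-4-{(E)-2-[4-(methoxymethoxy)phenyl]ethenyl}-6-{2-[4-(methoxymethoxy)phenyl]ethyl}oxan-2-one (C3 epimers, formed in the flask) | O=C(C1C(=O)O[C@@H](CCc2ccc(OCOC)cc2)C[C@@H]1/C=C/c1ccc(OCOC)cc1)n1ccnc1 | intermediate
19 | lithium (1E)-5-methoxy-1-[4-(methoxymethoxy)phenyl]hexa-1,3,5-trien-3-olate (γ-dienolate of 17, formed in the flask) | [Li]OC(/C=C/c1ccc(OCOC)cc1)=CC(=C)OC | intermediate
20 | (4R,6S)-3-{(3E,6E)-3-methoxy-7-[4-(methoxymethoxy)phenyl]-5-oxohepta-3,6-dienoyl}-4-{(E)-2-[4-(methoxymethoxy)phenyl]ethenyl}-6-{2-[4-(methoxymethoxy)phenyl]ethyl}oxan-2-one (C3 epimers) | O=C(C/C(OC)=C\C(=O)/C=C/c1ccc(OCOC)cc1)C1C(=O)O[C@@H](CCc2ccc(OCOC)cc2)C[C@@H]1/C=C/c1ccc(OCOC)cc1 | intermediate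
21 | (E)-1-{2,4-dihydroxy-6-methoxy-3-[(1E,3R,5S)-5-hydroxy-1,7-bis[4-(methoxymethoxy)phenyl]hept-1-en-3-yl]phenyl}-3-[4-(methoxymethoxy)phenyl]prop-2-en-1-one | COc1cc(O)c([C@@H](/C=C/c2ccc(OCOC)cc2)C[C@@H](O)CCc2ccc(OCOC)cc2)c(O)c1C(=O)/C=C/c1ccc(OCOC)cc1 | intermediate
22 | calyxin A, (E)-1-{2,4-dihydroxy-3-[(1E,3R,5S)-5-hydroxy-1,7-bis(4-hydroxyphenyl)hept-1-en-3-yl]-6-methoxyphenyl}-3-(4-hydroxyphenyl)prop-2-en-1-one | COc1cc(O)c([C@@H](/C=C/c2ccc(O)cc2)C[C@@H](O)CCc2ccc(O)cc2)c(O)c1C(=O)/C=C/c1ccc(O)cc1 | target

**Step count**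

Total step count: 14.
Longest linear sequence: 10 steps (steps 3, 4, 5, 6, 7, 8, 9, 12, 13, 14, from methyl 3-(4-hydroxyphenyl)propanoate).

**Steps most likely to fail**

Step 13 (closure of ring A). Proton transfer may hold 20 as the C3′ enolate, in which the lactone carbonyl is deactivated, while the base slowly cleaves the C3′–C4′ bond (retro-Claisen) or closes C5′ onto the enone terminus. The fallback sets out from lactone 10 (as its enolate 11) and aldehyde 2 and returns at 21. Commercial 4-methoxy-6-methyl-2H-pyran-2-one is condensed with 2 (Mg(OMe)2, MeOH, reflux) to give styrylpyranone F1. Enolate 11 is then added to F1 in THF at −78 °C. Attack at the pyranone carbonyl and ring opening (acyl transfer) should form the C3′–C4′ bond and release the C5′/C1′ dienolate beside a lactone carbonyl that is not yet enolised, so that ring A can close on warming before proton transfer intervenes.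

Step 12 (chain extension). The dienolate 19 may act only as a base toward the acidic C3′–H of imidazolide 18 (proton transfer, ketene formation and self-condensation), or be acylated on oxygen. The fallback sets out from acid 12 and dienone 17 and returns at 20. Acid 12 is converted under neutral conditions with 1-chloro-N,N,2-trimethylprop-1-en-1-amine into acid chloride F2. Dienolate 19 is silylated with Me3SiCl to give silyl dienol ether F3. The two are combined in CH2Cl2 at −78 → 0 °C; this base-free, Mukaiyama-type acylation of a 1,3-dioxygenated silyl dienol ether at its terminal carbon avoids the proton transfer.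

Step 8 (styryl transfer to the lactone). Protodeboronation of the electron-rich alkenyl boronate may outrun transmetalation, or the rhodium carbometalation may show poor facial selectivity. The fallback sets out from 9 and returns at 10. CuBr·SMe2-catalysed 1,4-addition of vinylmagnesium bromide (THF, −78 °C), for which attack anti to the C6 substituent of such dihydropyranones is well established, gives trans vinyl lactone F4. Cross-metathesis of F4 with styrene F5 (made from 2 by Wittig methylenation with Ph3P=CH2) under the second-generation Grubbs catalyst then installs the E styryl group.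

**Further compounds**

F1 | step 13 | 4-methoxy-6-{(E)-2-[4-(methoxymethoxy)phenyl]ethenyl}-2H-pyran-2-one | COc1cc(/C=C/c2ccc(OCOC)cc2)oc(=O)c1
F2 | step 12 | (4R,6S)-4-{(E)-2-[4-(methoxymethoxy)phenyl]ethenyl}-6-{2-[4-(methoxymethoxy)phenyl]ethyl}-2-oxooxane-3-carbonyl chloride (C3 epimers) | O=C(Cl)C1C(=O)O[C@@H](CCc2ccc(OCOC)cc2)C[C@@H]1/C=C/c1ccc(OCOC)cc1
F3 | step 12 | {[(1E)-5-methoxy-1-[4-(methoxymethoxy)phenyl]hexa-1,3,5-trien-3-yl]oxy}trimethylsilane | C=C(OC)C=C(O[Si](C)(C)C)/C=C/c1ccc(OCOC)cc1
F4 | step 8 | (4S,6S)-4-ethenyl-6-{2-[4-(methoxymethoxy)phenyl]ethyl}oxan-2-one | O=C1C[C@@H](C=C)C[C@H](CCc2ccc(OCOC)cc2)O1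
F5 | step 8 | 1-ethenyl-4-(methoxymethoxy)benzene | C=Cc1ccc(OCOC)cc1
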